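A direct plan would join a 4-silyloxysalicylaldehyde to the dihalobenzyl alcohol A1 as an ether and turn the aldehyde into the diazoketone A2.
It would close ring C by chiral dirhodium-carbene insertion into the O–CH2–aryl group to give the bromo-iodo-flavanone A3, then add both side chains by Heck and Stille couplings and desilylate.
Its weakest step would be the carbene C–H insertion that makes C2–C3: the carbene would be expected to attack the ether oxygen first (oxonium ylide, then a five-membered benzofuranone).
The sense of induction at C2 would also be known only after the run, so the ring closure and the only stereocentre would both be left to chance.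
Next would be the late prenyl transfer from tin on the complete flavanone: linear versus branched allyl coupling is uncertain, and hot DMF could open ring C and racemise C2 on the most precious material.
Third would be the oxidation-level shuffle (aldehyde to alcohol on ring B; aldehyde to acid, acid chloride and diazoketone on ring A, with diazomethane): about six steps that add no bond of the target skeleton.

**Plan of the new route**
The retrosynthesis cuts the C2–C1′ bond between ring C and ring B first, then the C–B, C3′–alkenyl and C5′–prenyl bonds of ring B.
Rings A and C are taken fused and flat as commercial 7-hydroxychromone; ring B is dressed separately from 2,6-dibromo-4-chlorophenol, whose halogens react in a fixed order, and is joined last.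
The feature used: C2 is at once the only stereocentre, the junction of rings B and C and, at the chromone oxidation level, the β-carbon of the vinylogous ester O1–C2=C3–C4=O, while C2′ and C6′ of ring B are unsubstituted.
A ligand-controlled conjugate arylation therefore makes this bond and the stereocentre in the final step, on the unprotected phenol: no carbene, no ring closure against a competing pathway, no coupling or deprotection on a flavanone, no redox shuffle.

Key step: step 5

Remark: 2,6-dibromo-4-chlorophenol, prenyl bromide, 2-methylbut-3-en-2-ol, 7-hydroxychromone, tetrahydroxydiboron and both enantiomers of t-BuPyOx are taken as commercial.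

Step 1
Reactants: 1 2,6-dibromo-4-chlorophenol
Product: 2 1,3-dibromo-5-chloro-2-methoxybenzene
Conditions: MeI, K2CO3, acetone, reflux
Reagents that add atoms: iodomethane, CI
Why: Williamson ether synthesis, in which the acidic, doubly ortho-brominated phenoxide is methylated by the small electrophile despite its flanking bromines.

Step 2
Reactants: 2 1,3-dibromo-5-chloro-2-methoxybenzene; 3 1-bromo-3-methylbut-2-ene (prenyl bromide)
Product: 5 1-bromo-5-chloro-2-methoxy-3-(3-methylbut-2-enyl)benzene, via aryllithium 4 (not isolated)
Conditions: n-BuLi (1.0 equiv), Et2O, −78 °C; then CuBr·SMe2 (10 mol %), 3, −78 to 0 °C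
Reagents that add atoms: n-butyllithium, [Li]CCCC (lithium of intermediate 4 only)
Why: Bromine–lithium exchange followed by copper-catalysed allylic substitution: one equivalent of n-BuLi exchanges one of the two equivalent C–Br bonds next to the coordinating methoxy group (C–Cl is inert at −78 °C and the aryllithium resists a second exchange), and the aryl–copper species displaces bromide at the unhindered CH2 terminus of prenyl bromide (SN2) rather than at the tertiary carbon, which should give the linear prenyl group.

Step 3
Reactants: 5 1-bromo-5-chloro-2-methoxy-3-(3-methylbut-2-enyl)benzene; 6 2-methylbut-3-en-2-ol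
Product: 7 (E)-4-[5-chloro-2-methoxy-3-(3-methylbut-2-enyl)phenyl]-2-methylbut-3-en-2-ol
Conditions: Pd(OAc)2 (3 mol %), P(o-tol)3 (8 mol %), Et3N, MeCN, 90 °C (sealed vessel)
Reagents that add atoms: none
Why: Heck reaction, in which zerovalent palladium with a triarylphosphine inserts into C–Br but not into C–Cl, aryl migration to the terminal carbon of the monosubstituted alkene and syn-β-hydride elimination give the E-styrene, the quaternary carbinol carbon offers no hydrogen for elimination toward a ketone, and the trisubstituted prenyl alkene does not compete.

Step 4
Reactants: 7 (E)-4-[5-chloro-2-methoxy-3-(3-methylbut-2-enyl)phenyl]-2-methylbut-3-en-2-ol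
Product: 8 {3-[(E)-3-hydroxy-3-methylbut-1-enyl]-4-methoxy-5-(3-methylbut-2-enyl)phenyl}boronic acid
Conditions: B2(OH)4 (3 equiv), PdCl(XPhos)(2′-amino-1,1′-biphenyl-2-yl) (second-generation XPhos palladacycle, 2 mol %), XPhos (4 mol %), KOAc (3 equiv), EtOH, 80 °C; neutral aqueous work-up
Reagents that add atoms: tetrahydroxydiboron, OB(O)B(O)O
Why: Miyaura borylation, in which the bulky electron-rich biarylphosphine lets zerovalent palladium add to the electron-rich C–Cl bond, acetate mediates boron-to-palladium transfer from tetrahydroxydiboron, and the free boronic acid forms directly without an ester cleavage while the alkenes and the tertiary alcohol are spectators in this weakly basic medium.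

Step 5
Reactants: 8 {3-[(E)-3-hydroxy-3-methylbut-1-enyl]-4-methoxy-5-(3-methylbut-2-enyl)phenyl}boronic acid; 9 7-hydroxy-4H-chromen-4-one (1.5 equiv)
Product: 10 (2S)-7-hydroxy-2-{3-[(E)-3-hydroxy-3-methylbut-1-enyl]-4-methoxy-5-(3-methylbut-2-enyl)phenyl}chroman-4-one
Conditions: Pd(OCOCF3)2 (5 mol %), (R)-t-BuPyOx [(R)-4-tert-butyl-2-(pyridin-2-yl)-4,5-dihydrooxazole] (6 mol %), NH4PF6 (30 mol %), H2O (5 equiv), ClCH2CH2Cl, 60 °C
Reagents that add atoms: none
Why: The cationic divalent palladium complex of (R)-t-BuPyOx takes the aryl group from 8 by transmetalation, binds the C2=C3 bond of 9 and inserts it into the Pd–aryl bond so that the aryl group goes to C2 and palladium to C3, and water then protonates the palladium enolate, which frees the chroman-4-one and returns the Pd–OH species without any change of oxidation state. The closest known reaction type is the palladium–pyridinooxazoline-catalysed asymmetric conjugate addition of arylboronic acids to chromones and other cyclic β-substituted enones. No ring is closed: rings A and C are already present in 9, ring B arrives with 8, and the only skeletal bond made is C2–C1′. The C2 stereocentre is controlled by the ligand alone, whose tert-butyl group fixes the orientation of the bound chromone in the insertion transition state; by the facial model of this catalyst family (the S ligand adds the aryl group to the face of a six-membered cyclic enone that corresponds to the Si face of C2 and would give 2R), the R ligand should deliver the aryl group to the Re face of C2 (priority O1 > C3 > H) and give 2S. The step needs 1,4-addition at C2 in preference to reaction at the side-chain alkenes and to protodeboronation: C2 is the only polarised alkene carbon present, the prenyl alkene is trisubstituted and the styrenyl alkene is 1,2-disubstituted next to a quaternary carbinol, so both are poor ligands for the hindered cationic catalyst, and the unsubstituted C2′ and C6′ of 8 allow transmetalation and insertion. The weakly acidic, base-free medium leaves the free 7-OH alone and gives the product no path for retro-oxa-Michael opening, so the stereocentre is made in the last step and meets no further reagent.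

**Compound list**
1 | 2,6-dibromo-4-chlorophenol | Oc1c(Br)cc(Cl)cc1Br | starting material
2 | 1,3-dibromo-5-chloro-2-methoxybenzene | COc1c(Br)cc(Cl)cc1Br | intermediate
3 | 1-bromo-3-methylbut-2-ene (prenyl bromide) | CC(C)=CCBr | starting material
4 | (3-bromo-5-chloro-2-methoxyphenyl)lithium | COc1c(Br)cc(Cl)cc1[Li] | intermediate
5 | 1-bromo-5-chloro-2-methoxy-3-(3-methylbut-2-enyl)benzene | COc1c(Br)cc(Cl)cc1CC=C(C)C | intermediate
6 | 2-methylbut-3-en-2-ol | C=CC(C)(C)O | starting material
7 | (E)-4-[5-chloro-2-methoxy-3-(3-methylbut-2-enyl)phenyl]-2-methylbut-3-en-2-ol | COc1c(/C=C/C(C)(C)O)cc(Cl)cc1CC=C(C)C | intermediate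
8 | {3-[(E)-3-hydroxy-3-methylbut-1-enyl]-4-methoxy-5-(3-methylbut-2-enyl)phenyl}boronic acid | COc1c(/C=C/C(C)(C)O)cc(B(O)O)cc1CC=C(C)C | intermediate
9 | 7-hydroxy-4H-chromen-4-one | O=c1ccoc2cc(O)ccc12 | starting material
10 | (2S)-7-hydroxy-2-{3-[(E)-3-hydroxy-3-methylbut-1-enyl]-4-methoxy-5-(3-methylbut-2-enyl)phenyl}chroman-4-one | COc1c(/C=C/C(C)(C)O)cc([C@@H]2CC(=O)c3ccc(O)cc3O2)cc1CC=C(C)C | target

**Count and risks**
Total steps: 5. Longest linear sequence: 5 steps (1 → 2 → 5 → 7 → 8 → 10); 3, 6 and 9 are bought.

Steps most likely to fail:

Step 5. Several processes could go wrong: protodeboronation of the electron-rich boronic acid before transmetalation; ionisation or 1,3-transposition of the tertiary allylic alcohol at the Lewis-acidic cationic palladium; loss of catalyst through insertion of the styrenyl alkene into the aryl–palladium bond; or incomplete facial selectivity. The fallback sets out from 8 and 9 and comes back at 10. It replaces the cationic palladium pathway by aryl transfer from neutral monovalent rhodium to a phenol-masked chromone. 9 would be silylated (TBDPSCl, imidazole, DMF, rt) to 7-(tert-butyldiphenylsilyloxy)-4H-chromen-4-one F1. 8 would then be added to F1 with [Rh(OH)((S)-BINAP)]2 in dioxane/H2O at 40–60 °C. This 1,4-addition runs through an aryl–rhodium species and a rhodium enolate with no acid or Lewis acid in the medium. The S ligand gives (S)-3-arylcyclohexanones from cyclohex-2-enone and so should address the Re face of C2. The product would be (2S)-7-(tert-butyldiphenylsilyloxy)-2-{3-[(E)-3-hydroxy-3-methylbut-1-enyl]-4-methoxy-5-(3-methylbut-2-enyl)phenyl}chroman-4-one F2. Desilylation with n-Bu4NF buffered by AcOH in THF at 0 °C should then give 10 without opening ring C.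

Step 4. The hydroxyboron reagent could activate the tertiary allylic C–OH bond toward zerovalent palladium (allylic borylation or reduction). The product could also protodeboronate in hot ethanol, or couple with unreacted chloride. The fallback sets out from 7 and comes back at 8. The free acid is no longer made directly; boron enters as a protected ester in an aprotic medium and is unmasked in a separate neutral step. 7 would be borylated with B2pin2, Pd2(dba)3, XPhos and KOAc in dioxane at 100 °C to (E)-4-[2-methoxy-3-(3-methylbut-2-enyl)-5-(4,4,5,5-tetramethyl-1,3,2-dioxaborolan-2-yl)phenyl]-2-methylbut-3-en-2-ol F3, which can be chromatographed. Oxidative cleavage of the pinacol unit with NaIO4 and NH4OAc in acetone/H2O at rt should then give 8.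

Step 2. The aryl-metal could attack the tertiary terminus of prenyl bromide (SN2′, giving the 1,1-dimethylallyl isomer), or Wurtz-type coupling of the allylic bromide could intervene. The fallback sets out from 2 (through 4) and comes back at 5. It removes the regiochemical question by using a symmetric allyl group and builds the dimethyl terminus by olefin metathesis. 4 would be quenched with allyl bromide (CuBr·SMe2, 10 mol %) to give 1-bromo-5-chloro-2-methoxy-3-(prop-2-enyl)benzene F4. Cross-metathesis of F4 with excess 2-methylbut-2-ene and RuCl2(=CHPh)(H2IMes)(PCy3) (second-generation Grubbs catalyst) in CH2Cl2 at 40 °C should give 5.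

**Further compounds**
F1 | step 5 | 7-(tert-butyldiphenylsilyloxy)-4H-chromen-4-one | O=c1ccoc2cc(O[Si](c3ccccc3)(c3ccccc3)C(C)(C)C)ccc12
F2 | step 5 | (2S)-7-(tert-butyldiphenylsilyloxy)-2-{3-[(E)-3-hydroxy-3-methylbut-1-enyl]-4-methoxy-5-(3-methylbut-2-enyl)phenyl}chroman-4-one | COc1c(/C=C/C(C)(C)O)cc([C@@H]2CC(=O)c3ccc(O[Si](c4ccccc4)(c4ccccc4)C(C)(C)C)cc3O2)cc1CC=C(C)C
F3 | step 4 | (E)-4-[2-methoxy-3-(3-methylbut-2-enyl)-5-(4,4,5,5-tetramethyl-1,3,2-dioxaborolan-2-yl)phenyl]-2-methylbut-3-en-2-ol | COc1c(/C=C/C(C)(C)O)cc(B2OC(C)(C)C(C)(C)O2)cc1CC=C(C)C
F4 | step 2 | 1-bromo-5-chloro-2-methoxy-3-(prop-2-enyl)benzene | COc1c(Br)cc(Cl)cc1CC=C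
A1 | direct plan | (3-bromo-5-iodo-4-methoxyphenyl)methanol | COc1c(Br)cc(CO)cc1I
A2 | direct plan | 1-{2-[(3-bromo-5-iodo-4-methoxyphenyl)methoxy]-4-(triisopropylsilyloxy)phenyl}-2-diazoethanone | [N-]=[N+]=CC(=O)c1ccc(O[Si](C(C)C)(C(C)C)C(C)C)cc1OCc1cc(Br)c(OC)c(I)c1
A3 | direct plan | (2S)-2-(3-bromo-5-iodo-4-methoxyphenyl)-7-(triisopropylsilyloxy)chroman-4-one | COc1c(I)cc([C@@H]2CC(=O)c3ccc(O[Si](C(C)C)(C(C)C)C(C)C)cc3O2)cc1Br
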